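**Plan**

- Locants (hydrindane numbering, kept throughout): C7a (quaternary, bears C8 = CH2OAc), C7, C6 (OAc), C5 (OH), C4 (CMe2), C3a, C3 (CHOAc), C2 (C–CH3), C1; C9 = CH2 on C3a; C10 = cyclopropane CH bonded to C9, C1 and C2.
- Retrosynthesis: the acetates and a C5 benzyl ether are adjusted last; C3–OAc and the C8/C6 oxygens go back to a C3 ketone and a C8→O6 γ-lactone; the cage is then cut at C2–C10, C1–C10 and C3a–C9, leaving enone 18 and the two-carbon vinyl-onium unit 19.
- Enabling feature: the oxygenated C3 lies between the methyl-bearing cyclopropane carbon C2 and the quaternary C3a. At the ketone level the ring C1–C2–C3–C3a–C7a is a 2-methylcyclopent-2-enone, whose α′-carbon (C3a), β-carbon (C1) and α-carbon (C2) are exactly the three sites that must bond to C9/C10.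
- Forward: cyclopentane first (keto ester 1), six-membered ring by Robinson annulation, gem-dimethylation, lactone ring (temporary C8–O6 tether), cyclopentenone, then one cascade closes the cyclopentane C3a–C9–C10–C1–C7a and the cyclopropane C1–C2–C10.
- Stereochemistry: C7a by catalytic asymmetric Michael addition; C6 by the lactone tether; C5 by axial hydride delivery; C3a, C10, C1 and C2 in the cascade (relayed from C7a); C3 by capture of the cyclopropylcarbinyl cation on its convex face.

Key step: step 11

Remark: the configurations at C3a in 12–18 and at C2 in 15–17 are erased in steps 10 and 11, so the epimers drawn are only the expected ones; in step 1 the ligand antipode that delivers (R)-3 is the one to be used.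

**Step 1**
Reactants: 1 tert-butyl 2-oxocyclopentane-1-carboxylate; 2 methyl vinyl ketone
Product: 3 tert-butyl (R)-2-oxo-1-(3-oxobutyl)cyclopentane-1-carboxylate
Conditions: [Pd((R)-BINAP)(H2O)2](OTf)2 (5 mol%), THF, −20 °C
Reagents that add atoms: none
Why: Catalytic enantioselective Michael addition of a cyclic β-keto ester to an enone through a chiral palladium enolate, whose ligand shields one enolate face so that the quaternary C7a is set as R.

**Step 2**
Reactants: 3 tert-butyl (R)-2-oxo-1-(3-oxobutyl)cyclopentane-1-carboxylate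
Product: 5 tert-butyl (7aR)-5-oxo-2,3,5,6,7,7a-hexahydro-1H-indene-7a-carboxylate, via ketol 4 (not isolated)
Conditions: pyrrolidine, AcOH, toluene, 80 °C
Reagents that add atoms: none
Why: Intramolecular aldol condensation (second stage of a Robinson annulation), in which the methyl ketone adds to the ring ketone and the ketol dehydrates to the conjugated enone; C7a is quaternary and cannot epimerise.

**Step 3**
Reactants: 5 tert-butyl (7aR)-5-oxo-2,3,5,6,7,7a-hexahydro-1H-indene-7a-carboxylate
Product: 7 tert-butyl (7aR)-4,4-dimethyl-5-oxo-1,2,4,5,6,7-hexahydro-7aH-indene-7a-carboxylate, via monomethyl enone 6 (not isolated)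
Conditions: KOtBu (3 equiv), MeI (excess), tBuOH–THF, 0 °C → rt
Reagents that add atoms: methyl iodide, CI
Why: Deconjugative α,α-dialkylation of an enone, in which the extended dienolate is methylated twice at C4, placing the gem-dimethyl group and moving the double bond to C3a=C3.

**Step 4**
Reactants: 7 tert-butyl (7aR)-4,4-dimethyl-5-oxo-1,2,4,5,6,7-hexahydro-7aH-indene-7a-carboxylate
Product: 9 (6S,7aR)-keto lactone (γ-lactone C8(=O)–O–C6, C5 ketone, C3a=C3 alkene), via carboxylic acid 8 (not isolated)
Conditions: CF3CO2H, CH2Cl2, 0 °C → rt, evaporate; then PhI(OH)OTs, CH2Cl2, 40 °C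
Reagents that add atoms: none
Why: Acidolysis of the tert-butyl ester followed by hypervalent-iodine lactonisation of a 5-oxo acid (oxidation of the ketone enol at C6, then intramolecular displacement by the carboxylate); the one-carbon tether from C7a can only bridge on its own face, so the C6–O bond is set cis to C8.

**Step 5**
Reactants: 9 (6S,7aR)-keto lactone
Product: 10 (5R,6S,7aR)-hydroxy lactone (5-OH cis to O6)
Conditions: NaBH4, MeOH–THF, −20 → 0 °C
Reagents that add atoms: none
Why: Hydride reduction of a cyclohexanone next to a gem-dimethyl group, where axial attack anti to the lactone bridge and to the axial methyl should give the equatorial alcohol cis to the C6 oxygen.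

**Step 6**
Reactants: 10 (5R,6S,7aR)-hydroxy lactone
Product: 11 5-O-benzyl ether of 10
Conditions: 2-benzyloxy-1-methylpyridinium triflate, MgO, PhCF3, 85 °C
Reagents that add atoms: 2-benzyloxy-1-methylpyridinium triflate, C[n+]1ccccc1OCc1ccccc1.[O-]S(=O)(=O)C(F)(F)F
Why: Benzyl transfer from a 2-benzyloxypyridinium salt under neutral conditions, suited to a hindered alcohol and harmless to the lactone and alkene.

**Step 7**
Reactants: 11 5-O-benzyl ether lactone
Product: 13 C3 alcohol (trans-fused hydrindane, 3a-H anti to the lactone bridge, 3-OH syn to 3a-H), via alkylborane 12 (not isolated)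
Conditions: BH3·THF, THF, 0 °C → rt; then 30% H2O2, aq NaHCO3, 0 °C
Reagents that add atoms: hydrogen peroxide, OO
Why: Hydroboration–oxidation, in which boron adds to the less substituted C3 and hydrogen to C3a in a syn fashion from the face away from the lactone bridge and the axial methyl.

**Step 8**
Reactants: 13 C3 alcohol
Product: 14 C3 ketone (trans-fused)
Conditions: Dess–Martin periodinane, NaHCO3, CH2Cl2, rt
Reagents that add atoms: none
Why: Buffered Dess–Martin oxidation of the secondary alcohol to the cyclopentanone without touching the lactone or benzyl ether.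

**Step 9**
Reactants: 14 C3 ketone
Product: 15 2-methyl ketone (methyl expected anti to C8; either C2 epimer serves)
Conditions: LiN(iPr)2, THF, −78 °C; MeI, −78 → −20 °C
Reagents that add atoms: methyl iodide, CI
Why: Kinetic enolate alkylation, in which the base removes the accessible C2 proton (C3a–H is flanked by two quaternary carbons) and the enolate is methylated.

**Step 10**
Reactants: 15 2-methyl ketone
Product: 18 2-methylcyclopent-2-enone (C1=C2, C3 ketone, lactone and benzyl ether retained), via selenide 16 (not isolated), via selenoxide 17 (not isolated)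
Conditions: LiN(iPr)2, THF, −78 °C; PhSeBr; then 30% H2O2, pyridine, CH2Cl2, 0 °C → rt
Reagents that add atoms: none
Why: α-Selenenylation of the C2 enolate and selenoxide syn-elimination towards the ring CH2 (C1) should give the conjugated 2-methylcyclopentenone.

**Step 11**
Reactants: 18 2-methylcyclopent-2-enone; 19 diphenyl(vinyl)sulfonium triflate
Product: 22 tetracyclic keto lactone (C3a–C9, C10–C1 and C10–C2 formed; cyclopropane C1–C2–C10 on the face of the five-membered ring syn to C8), via sulfonium ylide 20 (not isolated), via sulfonium enolate 21 (not isolated)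
Conditions: KN(SiMe3)2, THF, −78 → 0 °C; then 19, THF–DMF, −78 °C → rt
Reagents that add atoms: none
Why: Proposed new method: deprotonation of 18 at C3a gives the cross-conjugated dienolate, whose C3a adds to the vinylsulfonium salt to give ylide 20; the ylide carbon C10 then adds to the enone carbon C1 (21), and the enolate carbon C2 displaces Ph2S from C10, forming the C2–C10 bond. The closest known reaction types are the bicycloannulation of enone α′-enolates with vinylphosphonium salts to tricyclo[2.2.1.0(2,6)]heptan-3-ones and the Michael-initiated cyclopropanations of vinylsulfonium salts; the sulfonium is chosen because Ph2S leaves far more readily from the hindered secondary carbon. Two rings close: the cyclopentane C3a–C9–C10–C1–C7a by 5-exo-trig conjugate addition and the cyclopropane C1–C2–C10 by 3-exo-tet displacement. C3a is set in the first addition, expected syn to C8 because only that attack gives the cis-fused hydrindenone and the opposite face meets the axial hydrogens at C5 and C7; C10, C1 and C2 then follow from the two-carbon tether, which can only reach the same face of the five-membered ring. The step needs C- over O-alkylation at a carbon flanked by two quaternary centres, and conjugate addition of the ylide in preference to attack on the lactone carbonyl; the small, soft onium acceptor and the proximity of C1 are relied on for both, and the C10 configuration of 21 can equilibrate through the ylide until the sulfonium stands anti to C2.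

**Step 12**
Reactants: 22 tetracyclic keto lactone
Product: 23 triol (C8–OH, 6-OH, 3-OH on the concave side, that is 3-epi; 5-OBn)
Conditions: LiAlH4, THF, 0 °C → rt
Reagents that add atoms: none
Why: LiAlH4 opens the lactone to the C8/C6 diol and reduces the ketone from its open convex face (syn to C9), which is expected to leave the C3 hydroxyl on the concave side, epimeric to the target.

**Step 13**
Reactants: 23 triol
Product: 24 triacetate (3-epi, 5-OBn)
Conditions: Ac2O, DMAP, pyridine, 40 °C
Reagents that add atoms: acetic anhydride, CC(=O)OC(C)=O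
Why: DMAP-catalysed acetylation of the three free hydroxyl groups, while C5 stays benzylated.

**Step 14**
Reactants: 24 triacetate (3-epi)
Product: 25 5-O-benzyl ether of the target (C3 acetate syn to C9)
Conditions: CF3SO3H (2 mol%), AcOH, rt
Reagents that add atoms: acetic acid, CC(=O)O
Why: Acid-catalysed ionisation of the cyclopropylcarbinyl acetate to the bisected cyclopropylcarbinyl cation and recapture by acetic acid on the unhindered convex face (syn to C9, away from the C7 methylene) should give the more stable C3 epimer; the other acetates and the benzyl ether do not ionise.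

**Step 15**
Reactants: 25 5-O-benzyl ether of the target
Product: 26 target CNP0197219.1
Conditions: H2 (1 atm), Pd(OH)2/C, EtOAc, rt
Reagents that add atoms: none
Why: Hydrogenolysis of the benzyl ether under neutral conditions frees the C5 hydroxyl without acyl migration from O6 and should leave the cage cyclopropane intact.

**Compound list**

1 | tert-butyl 2-oxocyclopentane-1-carboxylate | CC(C)(C)OC(=O)C1CCCC1=O | starting material
2 | methyl vinyl ketone | CC(=O)C=C | starting material
3 | tert-butyl (R)-2-oxo-1-(3-oxobutyl)cyclopentane-1-carboxylate | CC(C)(C)OC(=O)[C@]1(CCC(C)=O)C(=O)CCC1 | intermediate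
4 | cis-fused ketol (3a-hydroxy-5-oxo bicyclic ester) | CC(C)(C)OC(=O)[C@]12CCC(=O)C[C@@]1(O)CCC2 | intermediate (not isolated)
5 | tert-butyl (7aR)-5-oxo-2,3,5,6,7,7a-hexahydro-1H-indene-7a-carboxylate | CC(C)(C)OC(=O)[C@]12CCC(=O)C=C1CCC2 | intermediate
6 | 4-methyl enone (monomethylation stage) | CC(C)(C)OC(=O)[C@]12CCC(=O)C(C)=C1CCC2 | intermediate (not isolated)
7 | tert-butyl (7aR)-4,4-dimethyl-5-oxo-1,2,4,5,6,7-hexahydro-7aH-indene-7a-carboxylate | CC(C)(C)OC(=O)[C@]12CCC(=O)C(C)(C)C1=CCC2 | intermediate
8 | (7aR)-4,4-dimethyl-5-oxo-1,2,4,5,6,7-hexahydro-7aH-indene-7a-carboxylic acid | OC(=O)[C@]12CCC(=O)C(C)(C)C1=CCC2 | intermediate (not isolated)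
9 | (6S,7aR)-keto lactone (C8(=O)–O–C6, C5 ketone, C3a=C3) | O=C1[C@]23C[C@H](O1)C(=O)C(C)(C)C2=CCC3 | intermediate
10 | (5R,6S,7aR)-hydroxy lactone | O=C1[C@]23C[C@H](O1)[C@H](O)C(C)(C)C2=CCC3 | intermediate
11 | 5-O-benzyl lactone | O=C1[C@]23C[C@H](O1)[C@H](OCc1ccccc1)C(C)(C)C2=CCC3 | intermediate
12 | C3 alkylborane | O=C1[C@]23C[C@H](O1)[C@H](OCc1ccccc1)C(C)(C)[C@@H]2[C@@H](B)CC3 | intermediate (not isolated)
13 | C3 alcohol (trans-fused) | O=C1[C@]23C[C@H](O1)[C@H](OCc1ccccc1)C(C)(C)[C@@H]2[C@@H](O)CC3 | intermediate
14 | C3 ketone (trans-fused) | O=C1[C@]23C[C@H](O1)[C@H](OCc1ccccc1)C(C)(C)[C@@H]2C(=O)CC3 | intermediate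
15 | 2-methyl C3 ketone | O=C1[C@]23C[C@H](O1)[C@H](OCc1ccccc1)C(C)(C)[C@@H]2C(=O)[C@@H](C)C3 | intermediate
16 | 2-methyl-2-(phenylselanyl) ketone | O=C1[C@]23C[C@H](O1)[C@H](OCc1ccccc1)C(C)(C)[C@@H]2C(=O)[C@@](C)([Se]c1ccccc1)C3 | intermediate (not isolated)
17 | selenoxide of 16 | O=C1[C@]23C[C@H](O1)[C@H](OCc1ccccc1)C(C)(C)[C@@H]2C(=O)[C@@](C)([Se](=O)c1ccccc1)C3 | intermediate (not isolated)
18 | 2-methylcyclopent-2-enone (C1=C2, C3 ketone) with lactone and 5-OBn | O=C1[C@]23C[C@H](O1)[C@H](OCc1ccccc1)C(C)(C)[C@@H]2C(=O)C(C)=C3 | intermediate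
19 | diphenyl(vinyl)sulfonium triflate | C=C[S+](c1ccccc1)c1ccccc1.[O-]S(=O)(=O)C(F)(F)F | starting material
20 | sulfonium ylide (C3a–C9 formed, carbanion at C10) | O=C1[C@]23C[C@H](O1)[C@H](OCc1ccccc1)C(C)(C)[C@@]2(C[CH-][S+](c1ccccc1)c1ccccc1)C(=O)C(C)=C3 | intermediate (not isolated)
21 | sulfonium enolate (C10–C1 formed, C2=C3 enolate) | O=C1[C@]23C[C@H](O1)[C@H](OCc1ccccc1)C(C)(C)[C@]24C[C@H]([S+](c1ccccc1)c1ccccc1)[C@H]3C(C)=C4[O-] | intermediate (not isolated)
22 | tetracyclic keto lactone | O=C1[C@]23C[C@H](O1)[C@H](OCc1ccccc1)C(C)(C)[C@]24C[C@@H]5[C@H]3[C@]5(C)C4=O | intermediate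
23 | triol, 3-epi, 5-OBn | OC[C@]12C[C@H](O)[C@H](OCc4ccccc4)C(C)(C)[C@]13C[C@@H]1[C@H]2[C@]1(C)[C@@H]3O | intermediate
24 | triacetate, 3-epi, 5-OBn | CC(=O)OC[C@]12C[C@H](OC(C)=O)[C@H](OCc4ccccc4)C(C)(C)[C@]13C[C@@H]1[C@H]2[C@]1(C)[C@@H]3OC(C)=O | intermediate
25 | 5-O-benzyl ether of the target | CC(=O)OC[C@]12C[C@H](OC(C)=O)[C@H](OCc4ccccc4)C(C)(C)[C@]13C[C@@H]1[C@H]2[C@]1(C)[C@H]3OC(C)=O | intermediate
26 | CNP0197219.1 (C3, C6 and C8 acetates, free 5-OH) | CC(=O)OC[C@]12C[C@H](OC(C)=O)[C@H](O)C(C)(C)[C@]13C[C@@H]1[C@H]2[C@]1(C)[C@H]3OC(C)=O | target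

Total step count: 15. Longest linear sequence: 15 steps (from 1).

**Steps most likely to fail**

1. Step 11. The first carbon–carbon bond must form at a carbon flanked by two quaternary centres, so O-alkylation or no reaction may win; attack may also come from the wrong face of the dienolate; and the ylide may acylate on the lactone carbonyl instead of adding to C1.
   Fallback (known chemistry), from 18 back to 22: O-allylation of the potassium dienolate (KN(SiMe3)2, allyl bromide, THF–DMPU) would give the allyl dienol ether F1. Its Claisen rearrangement (toluene, 110 °C) should form the C3a quaternary centre intramolecularly and give the C3a-allyl enone F2. Lemieux–Johnson cleavage (OsO4 cat., NaIO4, 2,6-lutidine, dioxane–water) of the terminal alkene gives aldehyde F3, and TsNHNH2 gives tosylhydrazone F4. Bamford–Stevens conditions (NaOMe, THF, 60 °C) generate the diazoalkane F5, which should add across the enone in an intramolecular 1,3-dipolar cycloaddition (C10 to C1, N to C2) to give the 1-pyrazoline F6. Irradiation (350 nm) extrudes N2 and closes C2–C10, giving 22.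

2. Step 14. The cyclopropylcarbinyl cation may leak into ring-opened homoallylic acetates or skeletal shifts, or be captured without facial preference.
   Fallback, from 22 back to 25, with no carbocation: NaBH4 (MeOH, 0 °C) should reduce only the ketone, giving the concave C3 alcohol lactone F7. This single free carbinol is then epimerised under thermodynamic control by reversible hydrogen transfer ((η5-C5Ph5)Ru(CO)2Cl, KOtBu cat., toluene, 50 °C) to the convex C3 alcohol lactone F8. LiAlH4 (THF, 0 °C) opens the lactone to the triol F9, and Ac2O, DMAP, pyridine gives 25.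

3. Step 4. The trivalent iodine reagent may oxidise the trisubstituted alkene in competition, or α-oxidation of the hindered ketone may stall.
   Fallback, from 7 back to 9, by stepwise halogenation and displacement: LiN(SiMe3)2 and Me3SiCl (THF, −78 °C) give the trimethylsilyl enol ether F10. N-Bromosuccinimide (THF, −78 °C) gives the C6 bromo ketone F11, whose epimers interconvert through the enol. CF3CO2H frees the bromo acid F12, and NaHCO3 in DMF closes the lactone by intramolecular SN2 displacement with inversion, giving 9.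

**Further compounds**

F1 | step 11 | allyl dienol ether of 18 | O=C1[C@]23C[C@H](O1)[C@H](OCc1ccccc1)C(C)(C)C2=C(OCC=C)C(C)=C3
F2 | step 11 | C3a-allyl enone (allyl syn to C8) | O=C1[C@]23C[C@H](O1)[C@H](OCc1ccccc1)C(C)(C)[C@@]2(CC=C)C(=O)C(C)=C3
F3 | step 11 | C3a-(2-oxoethyl) enone | O=C1[C@]23C[C@H](O1)[C@H](OCc1ccccc1)C(C)(C)[C@@]2(CC=O)C(=O)C(C)=C3
F4 | step 11 | tosylhydrazone of F3 | O=C1[C@]23C[C@H](O1)[C@H](OCc1ccccc1)C(C)(C)[C@@]2(CC=NNS(=O)(=O)c1ccc(C)cc1)C(=O)C(C)=C3
F5 | step 11 | diazoalkane | O=C1[C@]23C[C@H](O1)[C@H](OCc1ccccc1)C(C)(C)[C@@]2(CC=[N+]=[N-])C(=O)C(C)=C3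
F6 | step 11 | 1-pyrazoline (C10–C1 and N–C2 formed) | O=C1[C@]23C[C@H](O1)[C@H](OCc1ccccc1)C(C)(C)[C@]24C[C@@H](N=N5)[C@H]3[C@]5(C)C4=O
F7 | step 14 | concave C3 alcohol lactone | O=C1[C@]23C[C@H](O1)[C@H](OCc1ccccc1)C(C)(C)[C@]24C[C@@H]5[C@H]3[C@]5(C)[C@@H]4O
F8 | step 14 | convex C3 alcohol lactone | O=C1[C@]23C[C@H](O1)[C@H](OCc1ccccc1)C(C)(C)[C@]24C[C@@H]5[C@H]3[C@]5(C)[C@H]4O
F9 | step 14 | triol with target C3 configuration, 5-OBn | OC[C@]12C[C@H](O)[C@H](OCc4ccccc4)C(C)(C)[C@]13C[C@@H]1[C@H]2[C@]1(C)[C@H]3O
F10 | step 4 | trimethylsilyl enol ether of 7 | CC(C)(C)OC(=O)[C@]12CC=C(O[Si](C)(C)C)C(C)(C)C1=CCC2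
F11 | step 4 | C6 bromo ketone tert-butyl ester (Br anti to the ester) | CC(C)(C)OC(=O)[C@]12C[C@@H](Br)C(=O)C(C)(C)C1=CCC2
F12 | step 4 | C6 bromo keto acid | OC(=O)[C@]12C[C@@H](Br)C(=O)C(C)(C)C1=CCC2
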